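Late in a run of this scheme the second step goes on taking target while the first makes it for as long as substrate lasts, so a fixed reading time asks how soon the substrate has gone through.

    substrate → target, rate k1*[substrate]/(1 + ([substrate]/sat1)) (sat1 = 1.1 mM, k1 = 0.88 /s, Ea1 = 82.0 kJ/mol)
    target → over-reaction product (k2 = 0.0061 /s, Ea2 = 106 kJ/mol)
    substrate + target → side product (k3 = 4.0 /M/s, Ea3 = 57.0 kJ/mol)
    (constants at 80 °C)

all flasks: substrate 0.013 M; time 2.0 min

| run | temperature |
|---|---|
| cedar | 60 °C |
| larch | 20 °C |
| oak | 40 °C |
| birch | 80 °C |

- percentages count the substrate that a species holds: one side product counts as two
- the list of constants is for 80 °C, to be carried to other temperatures by the activation energies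

- the flask that comes out highest in amount of target, in percent of the substrate charged, or "all alike" when all lie within 1.5 percentage points (cedar / larch / oak / birch / all alike)
- target at the end, in percent of the substrate charged, cedar
- target at the end, in percent of the substrate charged, larch
- target at the end, in percent of the substrate charged, oak
- target at the end, in percent of the substrate charged, birch

The charge of 0.013 M stands 11.8 times above the constant 1.1 mM, so the first step starts saturated, close to zero order. I therefore carry one quantity, 14.6 s at 80 °C, the clearing clock: the charge divided by the starting rate of the first step.

I take it down in temperature by two ways, in powers of ten. From the activation energy, the Arrhenius law gives 0.728 decades between 80 °C and 60 °C, which puts the clock of cedar at 77.9 s. From the span, the first step speeds up 300 times from larch to birch, which is 2.48 decades, and an even share of a third of that puts the clock of cedar at 97.9 s. Both lie under the run of 120 s, so I expect cedar to clear within the run, though the span comes from the same activation energy, and this agreement tests my arithmetic and not the activation energy itself. They part by 20.0 s, and the even share is the one that cheats, because the law is straight in reciprocal temperature: the hot gap holds 0.728 decades and the cold gap between oak and larch holds 0.933.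

The clock of oak is 8.60 min and that of larch 73.7 min, both longer than the run, so run over clock gives what passes the first step: about 23.3 % in oak and 2.71 % in larch. Birch clears early, but its target then sits about 105 s against a half-life of 114 s by the second step, so birch loses about half of it. In cedar that half-life is 16.5 min, far longer than the run. I commit to cedar.

The forecast also names cedar, with 66.5 % (range 62 % to 71 %) for cedar, 2.6 % for larch, 18.4 % for oak and 40.5 % for birch, holding of the over-reaction that “at 60 °C that loss is negligible”. Its figures count target, whereas mine for oak and larch count what passes the first step, so the two differ.

The simulation gives cedar highest: 66.5 % in cedar, 2.56 % in larch, 18.6 % in oak and 39.9 % in birch. The clock of cedar, 1.30 min, falls between the reading at 1.00 min, with 16.3 % substrate, and the end, with 0 %. At 0.569 min in cedar the step to side product takes target 12 times as fast as the second step, and the half-life of target by the second step, 17 min, is long against the run of 2.0 min. In birch the clock reads 0.243 min, and substrate falls under a fiftieth of its charge at 0.264 min.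

The numbers are those of an exercise; the run is a simulation.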